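**Retrosynthetic overview**

- The strategy rests on the trans-(3R,4R)-3,4-bis(arylmethyl)-γ-butyrolactone. Lactone C3 carries the CH2 to ring A (the phenol ring with the anti 1,3-diol side chain) and lactone C4 carries the CH2 to ring B (the benzo ring of the (2S,3R)-dihydrobenzofuran). This is a butenolide that has accepted a benzylic nucleophile at C4 and a benzylic electrophile at C3.
- Key disconnection: C4–C(benzylic, ring B) and C3–CH2(ring A) are made in one flask. The lithiated dithiane of the dihydrobenzofuran aldehyde adds to (5R)-5-menthyloxy-2(5H)-furanone and the enolate is trapped with the ring A benzyl bromide. The acetal carbon C5 later becomes the lactone OCH2.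
- Dithiane half: Evans syn aldol of a (2-MOM-oxy-5-bromoaryl)acetyl oxazolidinone with O-benzylvanillin, reduction, acid ring closure to the trans dihydrobenzofuran, then Br → CHO → dithiane.
- Bromide half: MgCl2-catalysed anti aldol of the 2-benzyloxy analogue on the same auxiliary, reduction, silylation, then Br → CH2OH → CH2Br.
- Ring order: the furanone ring (from furfural) first, the dihydrofuran ring of the benzofuran second (step 9). No ring closes in the key step. The lactone ring is opened and re-closed in step 24, followed by fluoride and hydrogenolysis.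

Key step: step 22

Remark: ring A = phenol ring bearing the diol side chain, ring B = benzo ring of the dihydrobenzofuran, ring C = guaiacyl ring on C2 of the dihydrobenzofuran, ring D = guaiacyl ring on the carbinol carbon; the acid-mediated closure of step 9 is assumed to be under thermodynamic control and to give the trans ring, as is usual for 2-aryl-3-hydroxymethyl-2,3-dihydrobenzofurans. (TBS = tert-butyldimethylsilyl, TMS = trimethylsilyl, Bn = benzyl, MOM = methoxymethyl.)

**Butenolide**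

Step 1
Reactants: 1 furfural
Product: 2 5-hydroxy-2(5H)-furanone (racemic)
Conditions: O2, hν (visible), methylene blue (3,7-bis(dimethylamino)phenothiazin-5-ium chloride, cat.), MeOH, rt
Reagents that add atoms: dioxygen, O=O
Why: Dye-sensitised singlet-oxygen [4+2] cycloaddition to the furan (photooxygenation), then methanolysis of the formyl group and collapse of the endoperoxide, should give the γ-hydroxybutenolide; the hemiacetal carbon forms racemic and is corrected in step 2.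

Step 2
Reactants: 2 5-hydroxy-2(5H)-furanone; 3 (1R,2S,5R)-menthol
Product: 5 (5R)-5-[(1R,2S,5R)-menthyloxy]-2(5H)-furanone, via epimeric menthyloxyfuranone 4 (not isolated)
Conditions: (+)-camphor-10-sulfonic acid (cat.), toluene, reflux, Dean–Stark; crystallisation from petroleum ether, mother liquor re-equilibrated with the same acid and recrystallised
Reagents that add atoms: none
Why: Acid-catalysed acetalisation of the cyclic hemiacetal with the chiral-pool alcohol gives both C5 epimers, which interconvert under acid, and the (5R) epimer should be harvested by crystallisation, so the acetal stereocentre is fixed by menthol.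

**Ring B half (dithiane)**

Step 3
Reactants: 6 5-bromo-2-hydroxy-3-methoxybenzaldehyde
Product: 7 5-bromo-3-methoxy-2-(methoxymethoxy)benzaldehyde
Conditions: MOMCl, i-Pr2NEt, CH2Cl2, 0 °C → rt
Reagents that add atoms: chloromethyl methyl ether, COCCl
Why: Williamson-type O-alkylation of the phenol; MOM is chosen because acid later unmasks this one phenol for the ring closure while the benzyl ether of ring C stays.

Step 4
Reactants: 7 5-bromo-3-methoxy-2-(methoxymethoxy)benzaldehyde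
Product: 9 2-[5-bromo-3-methoxy-2-(methoxymethoxy)phenyl]acetonitrile, via tosylvinylformamide 8 (not isolated)
Conditions: TosMIC, KOt-Bu, DME, −40 °C; then MeOH, reflux
Reagents that add atoms: tosylmethyl isocyanide, Cc1ccc(cc1)S(=O)(=O)C[N+]#[C-]
Why: van Leusen reductive cyanation: the TosMIC anion adds to the aldehyde and methanolysis of the N-(1-tosylvinyl)formamide with loss of sulfinate should give the one-carbon-homologated nitrile under base-only conditions that keep the MOM acetal and the aryl bromide.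

Step 5
Reactants: 9 2-[5-bromo-3-methoxy-2-(methoxymethoxy)phenyl]acetonitrile
Product: 10 2-[5-bromo-3-methoxy-2-(methoxymethoxy)phenyl]acetic acid
Conditions: KOH, EtOH–H2O, reflux; then 1 M HCl to pH 4, 0 °C
Reagents that add atoms: water, O; potassium hydroxide, [K+].[OH-]
Why: Base hydrolysis of the nitrile to the carboxylate, with cold mild acidification so that the MOM ether survives.

Step 6
Reactants: 10 2-[5-bromo-3-methoxy-2-(methoxymethoxy)phenyl]acetic acid; 11 (S)-4-benzyl-1,3-oxazolidin-2-one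
Product: 13 (4S)-4-benzyl-3-{[5-bromo-3-methoxy-2-(methoxymethoxy)phenyl]acetyl}-1,3-oxazolidin-2-one, via mixed pivalic anhydride 12 (not isolated)
Conditions: PivCl, Et3N, THF, −20 °C; then 11, LiCl, −20 °C → rt
Reagents that add atoms: none
Why: N-acylation of the Evans auxiliary through the mixed pivalic anhydride with LiCl/Et3N activation, the oxazolidinone attacking the unhindered arylacetyl carbonyl.

Step 7
Reactants: 13 ring B arylacetyl imide; 14 4-(benzyloxy)-3-methoxybenzaldehyde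
Product: 16 (2S,3S)-syn aldol imide of the ring B series, via dibutylboron enolate 15 (not isolated)
Conditions: Bu2BOTf, i-Pr2NEt, CH2Cl2, 0 °C; 14, −78 → 0 °C; then pH 7 buffer, MeOH, H2O2, 0 °C
Reagents that add atoms: none
Why: Evans syn aldol: the (Z)-boron enolate reacts through a Zimmerman–Traxler chair with the auxiliary dipole opposed, the aldehyde taking the enolate face away from the auxiliary benzyl group, which should set the aryl-bearing carbon (later C3 of the dihydrobenzofuran) and the syn carbinol as (2S,3S).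

Step 8
Reactants: 16 syn aldol imide
Product: 17 (1S,2R)-1-[4-(benzyloxy)-3-methoxyphenyl]-2-[5-bromo-3-methoxy-2-(methoxymethoxy)phenyl]propane-1,3-diol
Conditions: LiBH4, MeOH (2 equiv), THF, 0 °C
Reagents that add atoms: none
Why: Reductive cleavage of the N-acyl oxazolidinone with LiBH4 at the exocyclic carbonyl gives the primary alcohol and releases the auxiliary without touching a stereocentre.

Step 9
Reactants: 17 syn diol
Product: 18 {(2S,3R)-2-[4-(benzyloxy)-3-methoxyphenyl]-5-bromo-7-methoxy-2,3-dihydro-1-benzofuran-3-yl}methanol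
Conditions: HCl (1.25 M in MeOH), 0 → 40 °C
Reagents that add atoms: none
Why: Acid cleaves the MOM acetal and ionises the p-benzyloxybenzylic alcohol to a stabilised cation that the freed ortho phenol captures (SN1 cycloetherification, 5-exo); the reversible closure should settle on the trans ring, C3 being fixed by the aldol and C2 (S) by thermodynamic control.

Step 10
Reactants: 18 dihydrobenzofuran alcohol
Product: 19 TBS ether of 18
Conditions: TBSCl, imidazole, DMF, rt
Reagents that add atoms: tert-butyldimethylsilyl chloride, CC(C)(C)[Si](C)(C)Cl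
Why: Standard imidazole-promoted silylation of the primary alcohol.

Step 11
Reactants: 19 silylated aryl bromide
Product: 21 (2S,3R)-2-[4-(benzyloxy)-3-methoxyphenyl]-3-{[(tert-butyldimethylsilyl)oxy]methyl}-7-methoxy-2,3-dihydro-1-benzofuran-5-carbaldehyde, via aryllithium 20 (not isolated)
Conditions: t-BuLi (2.1 equiv), THF, −78 °C; DMF, −78 → 0 °C; H2O
Reagents that add atoms: N,N-dimethylformamide, CN(C)C=O
Why: Bromine–lithium exchange, much faster at −78 °C than any deprotonation, followed by formylation of the aryllithium with DMF (Bouveault aldehyde synthesis).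

Step 12
Reactants: 21 dihydrobenzofuran-5-carbaldehyde
Product: 22 2-{(2S,3R)-2-[4-(benzyloxy)-3-methoxyphenyl]-3-{[(tert-butyldimethylsilyl)oxy]methyl}-7-methoxy-2,3-dihydro-1-benzofuran-5-yl}-1,3-dithiane
Conditions: HS(CH2)3SH, BF3·OEt2 (cat.), CH2Cl2, −20 → 0 °C; Et3N quench
Reagents that add atoms: propane-1,3-dithiol, SCCCS
Why: Lewis-acid-catalysed dithioacetalisation of the aromatic aldehyde, run cold with catalytic BF3·OEt2 so that the silyl ether and the benzylic aryl ether of the dihydrobenzofuran should survive.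

**Ring A half (benzyl bromide)**

Step 13
Reactants: 6 5-bromo-2-hydroxy-3-methoxybenzaldehyde
Product: 23 2-(benzyloxy)-5-bromo-3-methoxybenzaldehyde
Conditions: BnBr, K2CO3, DMF, rt
Reagents that add atoms: benzyl bromide, BrCc1ccccc1
Why: Williamson benzylation of the phenol; this benzyl ether stays on ring A until the final hydrogenolysis.

Step 14
Reactants: 23 2-(benzyloxy)-5-bromo-3-methoxybenzaldehyde
Product: 25 2-[2-(benzyloxy)-5-bromo-3-methoxyphenyl]acetonitrile, via tosylvinylformamide 24 (not isolated)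
Conditions: TosMIC, KOt-Bu, DME, −40 °C; then MeOH, reflux
Reagents that add atoms: tosylmethyl isocyanide, Cc1ccc(cc1)S(=O)(=O)C[N+]#[C-]
Why: van Leusen reductive cyanation, as in step 4.

Step 15
Reactants: 25 arylacetonitrile
Product: 26 2-[2-(benzyloxy)-5-bromo-3-methoxyphenyl]acetic acid
Conditions: KOH, EtOH–H2O, reflux; then 1 M HCl to pH 3
Reagents that add atoms: water, O; potassium hydroxide, [K+].[OH-]
Why: Base hydrolysis of the nitrile; benzyl ether and aryl bromide are inert.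

Step 16
Reactants: 26 arylacetic acid; 11 (S)-4-benzyl-1,3-oxazolidin-2-one
Product: 28 (4S)-4-benzyl-3-{[2-(benzyloxy)-5-bromo-3-methoxyphenyl]acetyl}-1,3-oxazolidin-2-one, via mixed pivalic anhydride 27 (not isolated)
Conditions: PivCl, Et3N, THF, −20 °C; then 11, LiCl, −20 °C → rt
Reagents that add atoms: none
Why: Mixed-anhydride N-acylation of the Evans auxiliary, as in step 6.

Step 17
Reactants: 28 ring A arylacetyl imide; 14 4-(benzyloxy)-3-methoxybenzaldehyde
Product: 29 (2R,3S)-anti aldol imide of the ring A series as its O-TMS ether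
Conditions: MgCl2 (0.2 equiv), Et3N, TMSCl, EtOAc, rt
Reagents that add atoms: chlorotrimethylsilane, C[Si](C)(C)Cl
Why: Evans magnesium-halide-catalysed anti aldol: soft enolisation gives the chelated (Z)-magnesium enolate, the aldehyde adds through a boat-like transition state on the face opposite the auxiliary benzyl group (the face used in alkylations), and silylation of the aldolate makes the addition irreversible, which should set the aryl-bearing carbon R and the anti carbinol S.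

Step 18
Reactants: 29 silylated anti aldol imide
Product: 31 (1S,2S)-2-[2-(benzyloxy)-5-bromo-3-methoxyphenyl]-1-[4-(benzyloxy)-3-methoxyphenyl]propane-1,3-diol, via silyl ether alcohol 30 (not isolated)
Conditions: LiBH4, MeOH (2 equiv), THF, 0 °C; then K2CO3 (cat.), MeOH, rt
Reagents that add atoms: none
Why: LiBH4 reductive cleavage of the imide, then base-catalysed methanolysis of the TMS ether once no carbonyl is left for a retro-aldol, so both stereocentres are kept.

Step 19
Reactants: 31 anti diol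
Product: 32 bis-TBS ether of 31
Conditions: TBSOTf, 2,6-lutidine, CH2Cl2, −78 → 0 °C
Reagents that add atoms: tert-butyldimethylsilyl trifluoromethanesulfonate, CC(C)(C)[Si](C)(C)OS(=O)(=O)C(F)(F)F
Why: Silyl triflate with a hindered pyridine base silylates both the primary and the hindered benzylic alcohol without ionising the benzylic position.

Step 20
Reactants: 32 bis-silylated aryl bromide
Product: 35 ring A benzyl alcohol, via aryllithium 33 (not isolated), via aldehyde 34 (not isolated)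
Conditions: t-BuLi (2.1 equiv), THF, −78 °C; DMF, −78 → 0 °C; then MeOH, NaBH4, 0 °C
Reagents that add atoms: N,N-dimethylformamide, CN(C)C=O
Why: Bromine–lithium exchange and DMF formylation (Bouveault), then borohydride reduction of the aldehyde in the same flask.

Step 21
Reactants: 35 ring A benzyl alcohol
Product: 36 ring A benzyl bromide
Conditions: CBr4, PPh3, 2,6-lutidine (0.5 equiv), CH2Cl2, 0 °C; used at once
Reagents that add atoms: carbon tetrabromide, BrC(Br)(Br)Br
Why: Appel bromination of the primary benzylic alcohol under buffered neutral conditions that spare the silyl ethers.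

**Union and endgame**

Step 22
Reactants: 22 dihydrobenzofuranyl dithiane; 5 (5R)-5-menthyloxy-2(5H)-furanone; 36 ring A benzyl bromide
Product: 39 (3R,4R,5R)-3-(ring A benzyl)-4-(2-aryl-1,3-dithian-2-yl)-5-menthyloxy lactone, via lithiated dithiane 37 (not isolated), via lithium enolate 38 (not isolated)
Conditions: n-BuLi, THF, −78 °C; 5, −78 °C; then 36, TMEDA, −78 → −20 °C
Reagents that add atoms: none
Why: n-BuLi removes the dithiane C2–H of 22, the most acidic proton present, and the sulfur- and aryl-stabilised carbanion 37 adds in a Michael sense to C4 of butenolide 5 to give lithium enolate 38, which is then benzylated at C3 by the p-alkoxybenzylic bromide 36 in an SN2 step. The closest known reaction type is the tandem conjugate addition–enolate alkylation of 5-alkoxy-2(5H)-furanones with lithiated 2-aryl-1,3-dithianes and benzylic bromides, the usual entry to trans-dibenzylbutyrolactone lignans. No ring is closed; the two new skeletal bonds are C4–C(dithiane) and C3–CH2(ring A). C4 is set by the acetal centre C5, the nucleophile entering the butenolide face anti to the menthyloxy group (4R), and C3 is set by C4, the bromide approaching the enolate anti to the bulky dithianyl group (3R, trans). The step needs 1,4- over 1,2-addition, which the soft delocalised anion and the hindered pseudo-ester carbonyl should secure, and C-monoalkylation ahead of proton transfer, which the reactive benzylic bromide with TMEDA at low temperature should secure. All other C–H bonds of the two halves are far less acidic than the dithiane proton, and silyl and benzyl ethers are inert to the enolate.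

Step 23
Reactants: 39 dithiane adduct
Product: 40 (3R,4R,5R)-3,4-bis(arylmethyl)-5-menthyloxy lactone
Conditions: NiCl2·6H2O, NaBH4, MeOH–THF, 0 °C → rt
Reagents that add atoms: none
Why: Nickel boride (Ni2B formed in the flask) reductively cleaves both C–S bonds to leave the ring B benzylic CH2; it is milder than Raney nickel, so the benzyl ethers and the benzylic C–O bonds of the dihydrobenzofuran and of the silylated carbinol should be spared.

Step 24
Reactants: 40 menthyloxy lactone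
Product: 43 fully protected (3R,4R)-lactone, via formyl acid 41 (not isolated), via hydroxy acid 42 (not isolated)
Conditions: NaBH4, KOH (aq), MeOH–THF, 0 °C → rt; then 2 M HCl to pH 3, rt
Reagents that add atoms: none
Why: Saponification of the pseudo-ester opens the acetal to the aldehyde carboxylate with loss of menthol, NaBH4 reduces the aldehyde at once, and acidification lactonises the γ-hydroxy acid (reductive acetal-to-lactone conversion), so C5 becomes the OCH2 while C3 and C4 are untouched.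

Step 25
Reactants: 43 protected lactone
Product: 44 tri-O-benzyl triol
Conditions: Bu4NF, AcOH, THF, 0 °C → rt
Reagents that add atoms: none
Why: Fluoride desilylation of the three TBS ethers, buffered with acetic acid to protect the lactone, done while the phenols are still benzylated so that no quinone methide pathway is open.

Step 26
Reactants: 44 tri-O-benzyl triol
Product: 45 CNP0186558.2 (target)
Conditions: H2 (1 atm), 10% Pd/C, EtOAc–MeOH, rt
Reagents that add atoms: none
Why: Catalytic hydrogenolysis of the three aryl benzyl ethers under neutral conditions, which cleaves ArO–CH2Ph faster than the benzylic C–O bonds of the carbinol and of the dihydrobenzofuran and avoids the acid that would cyclise the free ring A phenol onto the carbinol.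

**Compound list**

1 | furfural (furan-2-carbaldehyde) | O=Cc1ccco1 | starting material
2 | 5-hydroxy-2(5H)-furanone (racemic) | OC1OC(=O)C=C1 | intermediate
3 | (1R,2S,5R)-menthol | C[C@@H]1CC[C@H]([C@@H](C1)O)C(C)C | starting material
4 | 5-[(1R,2S,5R)-menthyloxy]-2(5H)-furanone, mixture of C5 epimers | C[C@@H]1CC[C@@H](C(C)C)[C@@H](C1)OC2OC(=O)C=C2 | intermediate
5 | (5R)-5-[(1R,2S,5R)-menthyloxy]-2(5H)-furanone | C[C@@H]1CC[C@@H](C(C)C)[C@@H](C1)O[C@@H]2OC(=O)C=C2 | intermediate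
6 | 5-bromo-2-hydroxy-3-methoxybenzaldehyde | COc1cc(Br)cc(C=O)c1O | starting material
7 | 5-bromo-3-methoxy-2-(methoxymethoxy)benzaldehyde | COCOc1c(C=O)cc(Br)cc1OC | intermediate
8 | N-{2-[5-bromo-3-methoxy-2-(methoxymethoxy)phenyl]-1-tosylethenyl}formamide (potassium salt in the flask) | COCOc1c(C=C(NC=O)S(=O)(=O)c2ccc(C)cc2)cc(Br)cc1OC | intermediate
9 | 2-[5-bromo-3-methoxy-2-(methoxymethoxy)phenyl]acetonitrile | COCOc1c(CC#N)cc(Br)cc1OC | intermediate
10 | 2-[5-bromo-3-methoxy-2-(methoxymethoxy)phenyl]acetic acid | COCOc1c(CC(=O)O)cc(Br)cc1OC | intermediate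
11 | (S)-4-benzyl-1,3-oxazolidin-2-one | O=C1N[C@@H](Cc2ccccc2)CO1 | starting material
12 | mixed anhydride of 10 with pivalic acid | COCOc1c(CC(=O)OC(=O)C(C)(C)C)cc(Br)cc1OC | intermediate
13 | (4S)-4-benzyl-3-{[5-bromo-3-methoxy-2-(methoxymethoxy)phenyl]acetyl}-1,3-oxazolidin-2-one | COCOc1c(CC(=O)N2C(=O)OC[C@@H]2Cc2ccccc2)cc(Br)cc1OC | intermediate
14 | 4-(benzyloxy)-3-methoxybenzaldehyde (O-benzylvanillin) | COc1cc(C=O)ccc1OCc1ccccc1 | starting material
15 | (Z)-dibutylboron enolate of 13 | CCCCB(CCCC)O/C(N1C(=O)OC[C@@H]1Cc1ccccc1)=C\c1cc(Br)cc(OC)c1OCOC | intermediate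
16 | (4S)-4-benzyl-3-{(2S,3S)-3-[4-(benzyloxy)-3-methoxyphenyl]-2-[5-bromo-3-methoxy-2-(methoxymethoxy)phenyl]-3-hydroxypropanoyl}-1,3-oxazolidin-2-one | COc1cc([C@@H](O)[C@@H](C(=O)N2C(=O)OC[C@@H]2Cc2ccccc2)c2cc(Br)cc(OC)c2OCOC)ccc1OCc1ccccc1 | intermediate
17 | (1S,2R)-1-[4-(benzyloxy)-3-methoxyphenyl]-2-[5-bromo-3-methoxy-2-(methoxymethoxy)phenyl]propane-1,3-diol | COc1cc([C@@H](O)[C@@H](CO)c2cc(Br)cc(OC)c2OCOC)ccc1OCc1ccccc1 | intermediate
18 | {(2S,3R)-2-[4-(benzyloxy)-3-methoxyphenyl]-5-bromo-7-methoxy-2,3-dihydro-1-benzofuran-3-yl}methanol | Brc1cc(OC)c2c(c1)[C@H](CO)[C@@H](c1ccc(OCc3ccccc3)c(OC)c1)O2 | intermediate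
19 | (2S,3R)-2-[4-(benzyloxy)-3-methoxyphenyl]-5-bromo-3-{[(tert-butyldimethylsilyl)oxy]methyl}-7-methoxy-2,3-dihydro-1-benzofuran | Brc1cc(OC)c2c(c1)[C@H](CO[Si](C)(C)C(C)(C)C)[C@@H](c1ccc(OCc3ccccc3)c(OC)c1)O2 | intermediate
20 | 5-lithio derivative of 19 (Li in place of Br) | [Li]c1cc(OC)c2c(c1)[C@H](CO[Si](C)(C)C(C)(C)C)[C@@H](c1ccc(OCc3ccccc3)c(OC)c1)O2 | intermediate
21 | (2S,3R)-2-[4-(benzyloxy)-3-methoxyphenyl]-3-{[(tert-butyldimethylsilyl)oxy]methyl}-7-methoxy-2,3-dihydro-1-benzofuran-5-carbaldehyde | O=Cc1cc(OC)c2c(c1)[C@H](CO[Si](C)(C)C(C)(C)C)[C@@H](c1ccc(OCc3ccccc3)c(OC)c1)O2 | intermediate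
22 | 2-{(2S,3R)-2-[4-(benzyloxy)-3-methoxyphenyl]-3-{[(tert-butyldimethylsilyl)oxy]methyl}-7-methoxy-2,3-dihydro-1-benzofuran-5-yl}-1,3-dithiane | S1CCCSC1c1cc(OC)c2c(c1)[C@H](CO[Si](C)(C)C(C)(C)C)[C@@H](c1ccc(OCc3ccccc3)c(OC)c1)O2 | intermediate
23 | 2-(benzyloxy)-5-bromo-3-methoxybenzaldehyde | COc1cc(Br)cc(C=O)c1OCc1ccccc1 | intermediate
24 | N-{2-[2-(benzyloxy)-5-bromo-3-methoxyphenyl]-1-tosylethenyl}formamide (potassium salt in the flask) | COc1cc(Br)cc(C=C(NC=O)S(=O)(=O)c2ccc(C)cc2)c1OCc1ccccc1 | intermediate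
25 | 2-[2-(benzyloxy)-5-bromo-3-methoxyphenyl]acetonitrile | COc1cc(Br)cc(CC#N)c1OCc1ccccc1 | intermediate
26 | 2-[2-(benzyloxy)-5-bromo-3-methoxyphenyl]acetic acid | COc1cc(Br)cc(CC(=O)O)c1OCc1ccccc1 | intermediate
27 | mixed anhydride of 26 with pivalic acid | COc1cc(Br)cc(CC(=O)OC(=O)C(C)(C)C)c1OCc1ccccc1 | intermediate
28 | (4S)-4-benzyl-3-{[2-(benzyloxy)-5-bromo-3-methoxyphenyl]acetyl}-1,3-oxazolidin-2-one | COc1cc(Br)cc(CC(=O)N2C(=O)OC[C@@H]2Cc2ccccc2)c1OCc1ccccc1 | intermediate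
29 | (4S)-4-benzyl-3-{(2R,3S)-2-[2-(benzyloxy)-5-bromo-3-methoxyphenyl]-3-[4-(benzyloxy)-3-methoxyphenyl]-3-[(trimethylsilyl)oxy]propanoyl}-1,3-oxazolidin-2-one | COc1cc([C@@H](O[Si](C)(C)C)[C@H](C(=O)N2C(=O)OC[C@@H]2Cc2ccccc2)c2cc(Br)cc(OC)c2OCc2ccccc2)ccc1OCc1ccccc1 | intermediate
30 | (2S,3S)-2-[2-(benzyloxy)-5-bromo-3-methoxyphenyl]-3-[4-(benzyloxy)-3-methoxyphenyl]-3-[(trimethylsilyl)oxy]propan-1-ol | COc1cc([C@@H](O[Si](C)(C)C)[C@H](CO)c2cc(Br)cc(OC)c2OCc2ccccc2)ccc1OCc1ccccc1 | intermediate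
31 | (1S,2S)-2-[2-(benzyloxy)-5-bromo-3-methoxyphenyl]-1-[4-(benzyloxy)-3-methoxyphenyl]propane-1,3-diol | COc1cc([C@@H](O)[C@H](CO)c2cc(Br)cc(OC)c2OCc2ccccc2)ccc1OCc1ccccc1 | intermediate
32 | (1S,2S)-2-[2-(benzyloxy)-5-bromo-3-methoxyphenyl]-1-[4-(benzyloxy)-3-methoxyphenyl]-1,3-bis[(tert-butyldimethylsilyl)oxy]propane | COc1cc([C@@H](O[Si](C)(C)C(C)(C)C)[C@H](CO[Si](C)(C)C(C)(C)C)c2cc(Br)cc(OC)c2OCc2ccccc2)ccc1OCc1ccccc1 | intermediate
33 | aryllithium from 32 (Li in place of Br) | COc1cc([C@@H](O[Si](C)(C)C(C)(C)C)[C@H](CO[Si](C)(C)C(C)(C)C)c2cc([Li])cc(OC)c2OCc2ccccc2)ccc1OCc1ccccc1 | intermediate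
34 | 4-(benzyloxy)-3-{(1S,2S)-1-[4-(benzyloxy)-3-methoxyphenyl]-1,3-bis[(tert-butyldimethylsilyl)oxy]propan-2-yl}-5-methoxybenzaldehyde | COc1cc([C@@H](O[Si](C)(C)C(C)(C)C)[C@H](CO[Si](C)(C)C(C)(C)C)c2cc(C=O)cc(OC)c2OCc2ccccc2)ccc1OCc1ccccc1 | intermediate
35 | (4-(benzyloxy)-3-{(1S,2S)-1-[4-(benzyloxy)-3-methoxyphenyl]-1,3-bis[(tert-butyldimethylsilyl)oxy]propan-2-yl}-5-methoxyphenyl)methanol | COc1cc([C@@H](O[Si](C)(C)C(C)(C)C)[C@H](CO[Si](C)(C)C(C)(C)C)c2cc(CO)cc(OC)c2OCc2ccccc2)ccc1OCc1ccccc1 | intermediate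
36 | 2-(benzyloxy)-5-(bromomethyl)-1-{(1S,2S)-1-[4-(benzyloxy)-3-methoxyphenyl]-1,3-bis[(tert-butyldimethylsilyl)oxy]propan-2-yl}-3-methoxybenzene (ring A benzyl bromide) | COc1cc([C@@H](O[Si](C)(C)C(C)(C)C)[C@H](CO[Si](C)(C)C(C)(C)C)c2cc(CBr)cc(OC)c2OCc2ccccc2)ccc1OCc1ccccc1 | intermediate
37 | 2-lithio derivative of dithiane 22 | [Li]C1(SCCCS1)c1cc(OC)c2c(c1)[C@H](CO[Si](C)(C)C(C)(C)C)[C@@H](c1ccc(OCc3ccccc3)c(OC)c1)O2 | intermediate
38 | lithium enolate of the (4R,5R)-4-(2-aryl-1,3-dithian-2-yl)-5-menthyloxy lactone | C[C@@H]1CC[C@@H](C(C)C)[C@@H](C1)O[C@@H]2OC(O[Li])=C[C@H]2C3(SCCCS3)c4cc(OC)c5c(c4)[C@H](CO[Si](C)(C)C(C)(C)C)[C@@H](c4ccc(OCc6ccccc6)c(OC)c4)O5 | intermediate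
39 | (3R,4R,5R)-3-(4-(benzyloxy)-3-{(1S,2S)-1-[4-(benzyloxy)-3-methoxyphenyl]-1,3-bis(TBS-oxy)propan-2-yl}-5-methoxybenzyl)-4-(2-{(2S,3R)-2-[4-(benzyloxy)-3-methoxyphenyl]-3-(TBS-oxymethyl)-7-methoxy-2,3-dihydro-1-benzofuran-5-yl}-1,3-dithian-2-yl)-5-[(1R,2S,5R)-menthyloxy]dihydrofuran-2(3H)-one | C[C@@H]1CC[C@@H](C(C)C)[C@@H](C1)O[C@@H]2OC(=O)[C@H](Cc4cc([C@@H](CO[Si](C)(C)C(C)(C)C)[C@H](O[Si](C)(C)C(C)(C)C)c5ccc(OCc6ccccc6)c(OC)c5)c(OCc5ccccc5)c(OC)c4)[C@H]2C3(SCCCS3)c4cc(OC)c5c(c4)[C@H](CO[Si](C)(C)C(C)(C)C)[C@@H](c4ccc(OCc6ccccc6)c(OC)c4)O5 | intermediate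
40 | (3R,4R,5R)-lactone as 39 with CH2 in place of the dithiane carbon | C[C@@H]1CC[C@@H](C(C)C)[C@@H](C1)O[C@@H]2OC(=O)[C@H](Cc4cc([C@@H](CO[Si](C)(C)C(C)(C)C)[C@H](O[Si](C)(C)C(C)(C)C)c5ccc(OCc6ccccc6)c(OC)c5)c(OCc5ccccc5)c(OC)c4)[C@H]2Cc4cc(OC)c5c(c4)[C@H](CO[Si](C)(C)C(C)(C)C)[C@@H](c4ccc(OCc6ccccc6)c(OC)c4)O5 | intermediate
41 | (2R,3R)-2-(ring A benzyl)-3-formyl-4-(dihydrobenzofuran-5-yl)butanoic acid, protected as in 40 (potassium salt in the flask) | OC(=O)[C@H](Cc4cc([C@@H](CO[Si](C)(C)C(C)(C)C)[C@H](O[Si](C)(C)C(C)(C)C)c5ccc(OCc6ccccc6)c(OC)c5)c(OCc5ccccc5)c(OC)c4)[C@H](C=O)Cc4cc(OC)c5c(c4)[C@H](CO[Si](C)(C)C(C)(C)C)[C@@H](c4ccc(OCc6ccccc6)c(OC)c4)O5 | intermediate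
42 | (2R,3R)-2-(ring A benzyl)-3-(hydroxymethyl)-4-(dihydrobenzofuran-5-yl)butanoic acid, protected as in 40 | OC(=O)[C@H](Cc4cc([C@@H](CO[Si](C)(C)C(C)(C)C)[C@H](O[Si](C)(C)C(C)(C)C)c5ccc(OCc6ccccc6)c(OC)c5)c(OCc5ccccc5)c(OC)c4)[C@H](CO)Cc4cc(OC)c5c(c4)[C@H](CO[Si](C)(C)C(C)(C)C)[C@@H](c4ccc(OCc6ccccc6)c(OC)c4)O5 | intermediate
43 | (3R,4R)-lactone of the target bearing three benzyl ethers (phenols of rings A, C, D) and three TBS ethers (both CH2OH and the carbinol) | COc1cc([C@@H](O[Si](C)(C)C(C)(C)C)[C@H](CO[Si](C)(C)C(C)(C)C)c2cc(C[C@H]3C(=O)OC[C@@H]3Cc3cc(OC)c4c(c3)[C@H](CO[Si](C)(C)C(C)(C)C)[C@@H](c3ccc(OCc5ccccc5)c(OC)c3)O4)cc(OC)c2OCc2ccccc2)ccc1OCc1ccccc1 | intermediate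
44 | tri-O-benzyl ether of the target (phenols of rings A, C, D benzylated, all alcohols free) | COc1cc([C@@H](O)[C@H](CO)c2cc(C[C@H]3C(=O)OC[C@@H]3Cc3cc(OC)c4c(c3)[C@H](CO)[C@@H](c3ccc(OCc5ccccc5)c(OC)c3)O4)cc(OC)c2OCc2ccccc2)ccc1OCc1ccccc1 | intermediate
45 | (3R,4R)-3-{3-[(1S,2S)-1,3-dihydroxy-1-(4-hydroxy-3-methoxyphenyl)propan-2-yl]-4-hydroxy-5-methoxybenzyl}-4-{[(2S,3R)-2-(4-hydroxy-3-methoxyphenyl)-3-(hydroxymethyl)-7-methoxy-2,3-dihydro-1-benzofuran-5-yl]methyl}dihydrofuran-2(3H)-one (CNP0186558.2) | COc1cc([C@@H](O)[C@H](CO)c2cc(C[C@H]3C(=O)OC[C@@H]3Cc3cc(OC)c4c(c3)[C@H](CO)[C@@H](c3ccc(O)c(OC)c3)O4)cc(OC)c2O)ccc1O | target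

**Count and risks**

Total step count: 26. Longest linear sequence: 15 steps (6 → steps 3–12 → steps 22–26).

Steps most likely to fail:

1. Step 22 (key step). The enolate may be protonated or alkylated too slowly by the large bromide, leaving the unalkylated conjugate adduct, or trans selectivity may erode through enolate equilibration. The fallback sets out from 22 and 5 and returns at 43. The conjugate addition is run as before and enolate 38 is quenched with NH4Cl to give the C3-unsubstituted (4R,5R)-dithianyl menthyloxy lactone F1. NiCl2·6H2O/NaBH4 then gives the desulfurised menthyloxy lactone F2, and NaBH4/KOH followed by acid gives the (4R)-4-(arylmethyl)butyrolactone F3. Its lithium enolate (LiN(SiMe3)2, THF, −78 °C) is alkylated with 36 anti to the C4 substituent, the classical trans-selective lactone benzylation, which gives 43 directly.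

2. Step 17 (anti aldol). The stabilised arylacetyl enolate may add sluggishly to the electron-rich aldehyde, or the facial and anti selectivity may be poor. The fallback sets out from 26 and returns at 32. Acid 26 is acylated onto (R)-4-benzyl-1,3-oxazolidin-2-one to give the (4R)-arylacetyl imide F4. An Evans syn aldol (Bu2BOTf, i-Pr2NEt) with 14 gives the (2R,3R)-syn aldol imide F5, and LiBH4 gives the (1R,2S)-syn diol F6. Selective silylation (TBSCl, imidazole, 0 °C) gives the primary TBS ether F7. Mitsunobu inversion of the carbinol (4-nitrobenzoic acid, PPh3, diisopropyl azodicarboxylate, −20 °C) gives the (1S,2S)-4-nitrobenzoate F8, and K2CO3/MeOH gives the anti mono-TBS alcohol F9. TBSOTf/2,6-lutidine then gives 32.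

3. Step 12 (dithiane formation). The Lewis acid with the thiol may open the benzylic aryl ether of the dihydrobenzofuran with thiol capture, or strip the silyl ether. The fallback sets out from 19 and returns at 22. Aryllithium 20 (t-BuLi, −78 °C) is transmetalated with MgBr2·OEt2 to the arylmagnesium bromide F10. This is alkylated at carbon by 2-chloro-1,3-dithiane F11, made beforehand from 1,3-dithiane and N-chlorosuccinimide, to give 22 with no acid and no free aldehyde.

**Further compounds**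

F1 | step 22 | (4R,5R)-4-(2-{(2S,3R)-2-[4-(benzyloxy)-3-methoxyphenyl]-3-(TBS-oxymethyl)-7-methoxy-2,3-dihydro-1-benzofuran-5-yl}-1,3-dithian-2-yl)-5-[(1R,2S,5R)-menthyloxy]dihydrofuran-2(3H)-one | C[C@@H]1CC[C@@H](C(C)C)[C@@H](C1)O[C@@H]2OC(=O)C[C@H]2C3(SCCCS3)c4cc(OC)c5c(c4)[C@H](CO[Si](C)(C)C(C)(C)C)[C@@H](c4ccc(OCc6ccccc6)c(OC)c4)O5
F2 | step 22 | (4R,5R)-4-({(2S,3R)-2-[4-(benzyloxy)-3-methoxyphenyl]-3-(TBS-oxymethyl)-7-methoxy-2,3-dihydro-1-benzofuran-5-yl}methyl)-5-[(1R,2S,5R)-menthyloxy]dihydrofuran-2(3H)-one | C[C@@H]1CC[C@@H](C(C)C)[C@@H](C1)O[C@@H]2OC(=O)C[C@H]2Cc4cc(OC)c5c(c4)[C@H](CO[Si](C)(C)C(C)(C)C)[C@@H](c4ccc(OCc6ccccc6)c(OC)c4)O5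
F3 | step 22 | (4R)-4-({(2S,3R)-2-[4-(benzyloxy)-3-methoxyphenyl]-3-(TBS-oxymethyl)-7-methoxy-2,3-dihydro-1-benzofuran-5-yl}methyl)dihydrofuran-2(3H)-one | C1C(=O)OC[C@@H]1Cc1cc(OC)c2c(c1)[C@H](CO[Si](C)(C)C(C)(C)C)[C@@H](c1ccc(OCc3ccccc3)c(OC)c1)O2
F4 | step 17 | (4R)-4-benzyl-3-{[2-(benzyloxy)-5-bromo-3-methoxyphenyl]acetyl}-1,3-oxazolidin-2-one | COc1cc(Br)cc(CC(=O)N2C(=O)OC[C@H]2Cc2ccccc2)c1OCc1ccccc1
F5 | step 17 | (4R)-4-benzyl-3-{(2R,3R)-2-[2-(benzyloxy)-5-bromo-3-methoxyphenyl]-3-[4-(benzyloxy)-3-methoxyphenyl]-3-hydroxypropanoyl}-1,3-oxazolidin-2-one | COc1cc([C@H](O)[C@H](C(=O)N2C(=O)OC[C@H]2Cc2ccccc2)c2cc(Br)cc(OC)c2OCc2ccccc2)ccc1OCc1ccccc1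
F6 | step 17 | (1R,2S)-2-[2-(benzyloxy)-5-bromo-3-methoxyphenyl]-1-[4-(benzyloxy)-3-methoxyphenyl]propane-1,3-diol | COc1cc([C@H](O)[C@H](CO)c2cc(Br)cc(OC)c2OCc2ccccc2)ccc1OCc1ccccc1
F7 | step 17 | (1R,2S)-2-[2-(benzyloxy)-5-bromo-3-methoxyphenyl]-1-[4-(benzyloxy)-3-methoxyphenyl]-3-[(tert-butyldimethylsilyl)oxy]propan-1-ol | COc1cc([C@H](O)[C@H](CO[Si](C)(C)C(C)(C)C)c2cc(Br)cc(OC)c2OCc2ccccc2)ccc1OCc1ccccc1
F8 | step 17 | (1S,2S)-2-[2-(benzyloxy)-5-bromo-3-methoxyphenyl]-1-[4-(benzyloxy)-3-methoxyphenyl]-3-[(tert-butyldimethylsilyl)oxy]propyl 4-nitrobenzoate | COc1cc([C@@H](OC(=O)c2ccc(cc2)[N+](=O)[O-])[C@H](CO[Si](C)(C)C(C)(C)C)c2cc(Br)cc(OC)c2OCc2ccccc2)ccc1OCc1ccccc1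
F9 | step 17 | (1S,2S)-2-[2-(benzyloxy)-5-bromo-3-methoxyphenyl]-1-[4-(benzyloxy)-3-methoxyphenyl]-3-[(tert-butyldimethylsilyl)oxy]propan-1-ol | COc1cc([C@@H](O)[C@H](CO[Si](C)(C)C(C)(C)C)c2cc(Br)cc(OC)c2OCc2ccccc2)ccc1OCc1ccccc1
F10 | step 12 | {(2S,3R)-2-[4-(benzyloxy)-3-methoxyphenyl]-3-(TBS-oxymethyl)-7-methoxy-2,3-dihydro-1-benzofuran-5-yl}magnesium bromide | Br[Mg]c1cc(OC)c2c(c1)[C@H](CO[Si](C)(C)C(C)(C)C)[C@@H](c1ccc(OCc3ccccc3)c(OC)c1)O2
F11 | step 12 | 2-chloro-1,3-dithiane | ClC1SCCCS1
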